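## Retrosynthetic overview

1. Target 24 comes from 23 by removing the silyl cap on the alkyne. The only ring, the 1,2-dioxane O1–O2–C3–C4–C5–C6, is formed once, in the key step.
2. 23 comes from thioester 18 and iodide 8. The bond between ketal carbon C6 and the first CH2 of the C16 chain is made as an acyl–alkyl bond (alkylzinc plus thioester, Pd), and acidic MeOH then closes the ring in the same operation. The enabling feature: C6 is a ketone-level carbon placed 1,4 to the peroxy-bearing C3, so a C3–O–O–H group closes onto C6 by itself. The (3S,6R) ketal (OMe axial on C6, carbon substituents on C3 and C6 equatorial) should be the thermodynamic one, so only C3 has to be set.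
3. 18 comes from enal 13 and hydroperoxide 15 by enantioselective iminium-catalysed β-peroxidation (sets C3), then aldehyde to methyl ester. 13 comes from cross-metathesis of thioester 11 with crotonaldehyde.
4. 8 comes from Sonogashira union of the (E)-vinyl iodide 5 (Takai olefination of aldehyde 4) with pent-4-yn-1-ol, then OH to I.

Key step: step 12

Remark on the chemistry: in the target the C6 methoxy group is cis to the C3 CH2CO2Me group, which puts OMe axial and both carbon substituents equatorial in the chair; this isomer is assumed to be the thermodynamic ketal.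

## Route

Step 1
Reactants: 1 dec-9-yn-1-ol
Product: 3 10-(trimethylsilyl)dec-9-yn-1-ol, via bis-silyl ether 2 (not isolated)
Conditions: n-BuLi (2.2 equiv), THF, −78 °C; TMSCl (2.3 equiv), −78 → 0 °C; then 1 M HCl, 23 °C
Reagents that add atoms: chlorotrimethylsilane, C[Si](C)(C)Cl
Why: Double deprotonation (O–H and C(sp)–H) and bis-silylation, followed by selective acidic cleavage of the labile O–Si bond, should leave the C-silylated alkyne (alkyne C-silylation), which masks the terminal alkyne for the later Sonogashira and zinc chemistry.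

Step 2
Reactants: 3 10-(trimethylsilyl)dec-9-yn-1-ol
Product: 4 10-(trimethylsilyl)dec-9-ynal
Conditions: DMP (Dess–Martin periodinane), CH2Cl2, 0 → 23 °C
Reagents that add atoms: none
Why: Dess–Martin oxidation should take the primary alcohol to the aldehyde without over-oxidation and without touching the silylalkyne.

Step 3
Reactants: 4 10-(trimethylsilyl)dec-9-ynal
Product: 5 [(10E)-11-iodoundec-10-en-1-yn-1-yl]trimethylsilane
Conditions: CrCl2 (6 equiv), CHI3 (2 equiv), THF–1,4-dioxane, 0 → 23 °C
Reagents that add atoms: iodoform, IC(I)I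
Why: Takai olefination: the gem-dichromium species formed from CHI3 and CrCl2 adds to the aldehyde and eliminates to the vinyl iodide, the E geometry following from the anti arrangement of the substituents in the β-oxido dichromium intermediate.

Step 4
Reactants: 5 [(10E)-11-iodoundec-10-en-1-yn-1-yl]trimethylsilane; 6 pent-4-yn-1-ol
Product: 7 (6E)-16-(trimethylsilyl)hexadec-6-ene-4,15-diyn-1-ol
Conditions: PdCl2(PPh3)2 (3 mol %), CuI (6 mol %), Et3N, THF, 23 °C
Reagents that add atoms: none
Why: Sonogashira coupling of the vinyl iodide with the only free terminal alkyne should give the conjugated enyne with retention of the E geometry, the second alkyne being blocked by silicon.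

Step 5
Reactants: 7 (6E)-16-(trimethylsilyl)hexadec-6-ene-4,15-diyn-1-ol
Product: 8 [(10E)-16-iodohexadec-10-ene-1,12-diyn-1-yl]trimethylsilane
Conditions: I2, PPh3, imidazole, CH2Cl2, 0 °C
Reagents that add atoms: iodine, II
Why: Appel-type iodination converts the primary alcohol into the iodide by SN2 displacement of the oxyphosphonium group, leaving the enyne and silylalkyne alone.

Step 6
Reactants: 9 pent-4-enoyl chloride; 10 ethanethiol
Product: 11 S-ethyl pent-4-enethioate
Conditions: pyridine, CH2Cl2, 0 → 23 °C
Reagents that add atoms: none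
Why: S-Acylation of the thiol by the acid chloride installs the thioester that later serves as the chemoselective acyl donor for ketone formation.

Step 7
Reactants: 11 S-ethyl pent-4-enethioate; 12 (E)-but-2-enal
Product: 13 S-ethyl (4E)-6-oxohex-4-enethioate
Conditions: second-generation Grubbs catalyst RuCl2(SIMes)(PCy3)(=CHPh) (3 mol %), 12 (5 equiv), CH2Cl2, 40 °C
Reagents that add atoms: none
Why: Olefin cross-metathesis of a terminal alkene with an excess of the reluctant enal partner should give the cross product as the thermodynamically preferred E-enal, the remote thioester being a spectator.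

Step 8
Reactants: 14 2,3-dimethylbut-2-ene
Product: 15 2-methoxypropan-2-yl hydroperoxide
Conditions: O3, MeOH–CH2Cl2, −78 °C; N2 purge; used as a solution
Reagents that add atoms: ozone, [O-][O+]=O; methanol, CO
Why: Ozonolysis in methanol: the carbonyl oxide released on cycloreversion of the primary ozonide is trapped by MeOH to give the α-methoxy hydroperoxide, a ketal-protected form of H2O2.

Step 9
Reactants: 13 S-ethyl (4E)-6-oxohex-4-enethioate; 15 2-methoxypropan-2-yl hydroperoxide
Product: 16 S-ethyl (4S)-4-[(2-methoxypropan-2-yl)peroxy]-6-oxohexanethioate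
Conditions: (R)-2-{bis[3,5-bis(trifluoromethyl)phenyl](trimethylsilyloxy)methyl}pyrrolidine (10 mol %), PhCO2H (10 mol %), toluene, 0 °C
Reagents that add atoms: none
Why: Enantioselective iminium-catalysed oxa-Michael addition of a hydroperoxide to an enal: the hydroperoxide should add to the β-carbon of the E,s-trans iminium ion on the face opposite the diaryl(silyloxy)methyl group, which for the (R)-catalyst is expected to give the (S)-configured C–O bond (the enantiomeric catalyst is used if the sense proves opposite).

Step 10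
Reactants: 16 S-ethyl (4S)-4-[(2-methoxypropan-2-yl)peroxy]-6-oxohexanethioate
Product: 17 (3S)-6-(ethylsulfanyl)-3-[(2-methoxypropan-2-yl)peroxy]-6-oxohexanoic acid
Conditions: NaClO2, NaH2PO4, 2-methylbut-2-ene, t-BuOH–H2O, 0 °C, short reaction time
Reagents that add atoms: sodium chlorite, [Na+].[O-]Cl=O
Why: Pinnick oxidation under phosphate buffer with a hypochlorite scavenger should oxidise only the aldehyde, and since no base is present the β-peroxy stereocentre cannot be lost by elimination.

Step 11
Reactants: 17 (3S)-6-(ethylsulfanyl)-3-[(2-methoxypropan-2-yl)peroxy]-6-oxohexanoic acid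
Product: 18 methyl (3S)-6-(ethylsulfanyl)-3-[(2-methoxypropan-2-yl)peroxy]-6-oxohexanoate
Conditions: TMSCHN2, MeOH–toluene, 0 °C
Reagents that add atoms: (trimethylsilyl)diazomethane, C[Si](C)(C)C=[N+]=[N-]
Why: O-Methylation of the acid by the diazoalkane under neutral conditions avoids the base-induced β-elimination of the peroxide that an alkylation with base would risk.

Step 12
Reactants: 8 [(10E)-16-iodohexadec-10-ene-1,12-diyn-1-yl]trimethylsilane; 18 methyl (3S)-6-(ethylsulfanyl)-3-[(2-methoxypropan-2-yl)peroxy]-6-oxohexanoate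
Product: 23 methyl 2-[(3S,6R)-6-methoxy-6-[(6E)-16-(trimethylsilyl)hexadec-6-ene-4,15-diyn-1-yl]-1,2-dioxan-3-yl]acetate, via alkylzinc iodide 19 (not isolated), via ketone 20 (not isolated), via hydroperoxy ketone 21 (not isolated), via peroxyhemiketal 22 (not isolated)
Conditions: 8 (1.5 equiv), Zn dust, LiCl, THF, 40 °C; then 18, Pd(OH)2/C (5 mol %), THF–toluene–DMF, 23 °C; filtration through a short silica pad and evaporation; then MeOH, (+)-10-camphorsulfonic acid (20 mol %), 0 → 23 °C
Reagents that add atoms: methanol, CO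
Why: Zinc inserts into the primary C–I bond of 8, and a Fukuyama coupling (oxidative addition of zerovalent palladium into the C(acyl)–S bond of 18, transmetalation from 19, reductive elimination) forges the bond between the future ketal carbon and the first CH2 of the chain; the methyl ester, enyne and silylalkyne are untouched because alkylzinc iodides do not add to esters or ketones, and the unstrained peroxyketal is expected to survive. The silica pad removes zinc thiolate and palladium, which would otherwise reduce a free hydroperoxide; in acidic methanol the 2-methoxypropan-2-yl group of 20 is then lost as 2,2-dimethoxypropane and the freed hydroperoxide 21 adds to the γ-ketone (6-exo-trig attack of the terminal peroxy oxygen on the carbonyl carbon) to close the O1–O2–C3–C4–C5–C6 ring as hemiketal 22. Exchange of the anomeric OH for OMe through the ring peroxycarbenium ion is reversible, so the new stereocentre C6 is set under thermodynamic control by C3: the chair with OMe axial (anomeric effect of O1) and both carbon substituents equatorial is the (3S,6R) isomer. The closest known reaction types are the thioester–organozinc ketone synthesis on polyfunctional substrates and the acid-mediated conversion of γ-hydroperoxy ketones or their perketals into 3-alkoxy-1,2-dioxanes. The step needs chemoselectivity for the thioester over the ester, secured by the selective C–S oxidative addition, and configurational stability at C3, secured because the sequence is base-free and the β-peroxy ester therefore cannot undergo elimination and re-addition.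

Step 13
Reactants: 23 methyl 2-[(3S,6R)-6-methoxy-6-[(6E)-16-(trimethylsilyl)hexadec-6-ene-4,15-diyn-1-yl]-1,2-dioxan-3-yl]acetate
Product: 24 methyl 2-[(3S,6R)-6-[(6E)-hexadec-6-ene-4,15-diyn-1-yl]-6-methoxy-1,2-dioxan-3-yl]acetate
Conditions: K2CO3 (0.3 equiv), MeOH, 0 °C
Reagents that add atoms: none
Why: Base-catalysed methanolysis of the C(sp)–Si bond (alkyne protodesilylation) should free the terminal alkyne, the ketal being base-stable and the dialkyl peroxide being expected to tolerate brief exposure to carbonate at 0 °C.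

## Compound list

1 | dec-9-yn-1-ol | C#CCCCCCCCCO | starting material
2 | trimethyl{[10-(trimethylsilyl)dec-9-yn-1-yl]oxy}silane | C[Si](C)(C)OCCCCCCCCC#C[Si](C)(C)C | intermediate
3 | 10-(trimethylsilyl)dec-9-yn-1-ol | C[Si](C)(C)C#CCCCCCCCCO | intermediate
4 | 10-(trimethylsilyl)dec-9-ynal | C[Si](C)(C)C#CCCCCCCCC=O | intermediate
5 | [(10E)-11-iodoundec-10-en-1-yn-1-yl]trimethylsilane | C[Si](C)(C)C#CCCCCCCC/C=C/I | intermediate
6 | pent-4-yn-1-ol | C#CCCCO | starting material
7 | (6E)-16-(trimethylsilyl)hexadec-6-ene-4,15-diyn-1-ol | OCCCC#C/C=C/CCCCCCCC#C[Si](C)(C)C | intermediate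
8 | [(10E)-16-iodohexadec-10-ene-1,12-diyn-1-yl]trimethylsilane | ICCCC#C/C=C/CCCCCCCC#C[Si](C)(C)C | intermediate
9 | pent-4-enoyl chloride | C=CCCC(Cl)=O | starting material
10 | ethanethiol | CCS | starting material
11 | S-ethyl pent-4-enethioate | C=CCCC(=O)SCC | intermediate
12 | (E)-but-2-enal (crotonaldehyde) | C/C=C/C=O | starting material
13 | S-ethyl (4E)-6-oxohex-4-enethioate | CCSC(=O)CC/C=C/C=O | intermediate
14 | 2,3-dimethylbut-2-ene | CC(C)=C(C)C | starting material
15 | 2-methoxypropan-2-yl hydroperoxide | COC(C)(C)OO | intermediate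
16 | S-ethyl (4S)-4-[(2-methoxypropan-2-yl)peroxy]-6-oxohexanethioate | CCSC(=O)CC[C@@H](CC=O)OOC(C)(C)OC | intermediate
17 | (3S)-6-(ethylsulfanyl)-3-[(2-methoxypropan-2-yl)peroxy]-6-oxohexanoic acid | CCSC(=O)CC[C@@H](CC(=O)O)OOC(C)(C)OC | intermediate
18 | methyl (3S)-6-(ethylsulfanyl)-3-[(2-methoxypropan-2-yl)peroxy]-6-oxohexanoate | CCSC(=O)CC[C@@H](CC(=O)OC)OOC(C)(C)OC | intermediate
19 | [(6E)-16-(trimethylsilyl)hexadec-6-ene-4,15-diyn-1-yl]zinc iodide | I[Zn]CCCC#C/C=C/CCCCCCCC#C[Si](C)(C)C | intermediate
20 | methyl (3S,12E)-3-[(2-methoxypropan-2-yl)peroxy]-6-oxo-22-(trimethylsilyl)docos-12-ene-10,21-diynoate | C[Si](C)(C)C#CCCCCCCC/C=C/C#CCCCC(=O)CC[C@@H](CC(=O)OC)OOC(C)(C)OC | intermediate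
21 | methyl (3S,12E)-3-hydroperoxy-6-oxo-22-(trimethylsilyl)docos-12-ene-10,21-diynoate | C[Si](C)(C)C#CCCCCCCC/C=C/C#CCCCC(=O)CC[C@@H](CC(=O)OC)OO | intermediate
22 | methyl 2-[(3S)-6-hydroxy-6-[(6E)-16-(trimethylsilyl)hexadec-6-ene-4,15-diyn-1-yl]-1,2-dioxan-3-yl]acetate (C6 epimers) | C[Si](C)(C)C#CCCCCCCC/C=C/C#CCCCC1(O)CC[C@@H](CC(=O)OC)OO1 | intermediate
23 | methyl 2-[(3S,6R)-6-methoxy-6-[(6E)-16-(trimethylsilyl)hexadec-6-ene-4,15-diyn-1-yl]-1,2-dioxan-3-yl]acetate | C[Si](C)(C)C#CCCCCCCC/C=C/C#CCCC[C@]1(OC)CC[C@@H](CC(=O)OC)OO1 | intermediate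
24 | methyl 2-[(3S,6R)-6-[(6E)-hexadec-6-ene-4,15-diyn-1-yl]-6-methoxy-1,2-dioxan-3-yl]acetate (CNP0314169.1) | C#CCCCCCCC/C=C/C#CCCC[C@]1(OC)CC[C@@H](CC(=O)OC)OO1 | target

## Step count and risks

Total step count: 13.
Longest linear sequence: 7 steps (steps 1, 2, 3, 4, 5, 12, 13).

Steps most likely to fail:

**Step 12.** The O–O bond may be lost during the zinc/palladium stage (reduction by the zinc reagent or by palladium, or attack of the alkylzinc on a peroxide oxygen), or acyl transfer may be sluggish. The fallback changes the order of events so that no peroxide is present during the coupling; it sets out from 8 and 13 and returns to the route at 20. Zinc reagent 19 (from 8) is coupled under the same Pd(OH)2/C conditions with the thioester group of enal 13, whose aldehyde should be tolerated by the alkylzinc iodide. This should give the keto-enal (2E,12E)-6-oxo-22-(trimethylsilyl)docosa-2,12-diene-10,21-diynal F1. The iminium-catalysed peroxidation with 15 (as in step 9) then gives (3S,12E)-3-[(2-methoxypropan-2-yl)peroxy]-6-oxo-22-(trimethylsilyl)docos-12-ene-10,21-diynal F2. Pinnick oxidation gives (3S,12E)-3-[(2-methoxypropan-2-yl)peroxy]-6-oxo-22-(trimethylsilyl)docos-12-ene-10,21-diynoic acid F3, and TMSCHN2 gives keto ester 20. From 20 the acid/methanol stage of step 12 continues to 23.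

**Step 9.** Facial selectivity in the iminium addition may be poor, or the peroxy-enamine may collapse to the epoxide instead of being protonated. In the fallback the stereocentre is set by reagent-controlled allylation and transferred by SN2 displacement with inversion; it sets out from 6 and 15 and returns at 18. Alcohol 6 is oxidised with DMP to pent-4-ynal F4. Brown allylation with the Ipc2B(allyl) enantiomer derived from (+)-α-pinene is expected to give (4R)-oct-1-en-7-yn-4-ol F5. Mesylation (MsCl, Et3N) gives (4R)-oct-1-en-7-yn-4-yl methanesulfonate F6. Displacement with 15 and CsOH in DMF should give, with inversion, (4S)-4-[(2-methoxypropan-2-yl)peroxy]oct-1-en-7-yne F7. Ozonolysis of the alkene (the alkyne reacts much more slowly; Me2S work-up) gives (3S)-3-[(2-methoxypropan-2-yl)peroxy]hept-6-ynal F8. Pinnick oxidation gives (3S)-3-[(2-methoxypropan-2-yl)peroxy]hept-6-ynoic acid F9, and TMSCHN2 gives methyl (3S)-3-[(2-methoxypropan-2-yl)peroxy]hept-6-ynoate F10. Cleavage of the terminal alkyne with RuCl3/NaIO4 gives (4S)-6-methoxy-4-[(2-methoxypropan-2-yl)peroxy]-6-oxohexanoic acid F11. Thioesterification with 10 (DCC, DMAP) gives 18.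

**Step 13.** Carbonate may trigger opening of the β-peroxy ester (retro-oxa-Michael) or base-induced fragmentation of the peroxide during desilylation. In the fallback silicon is removed before any peroxide is present; it sets out from 7 and returns at 24. K2CO3/MeOH on 7 gives (6E)-hexadec-6-ene-4,15-diyn-1-ol F12. I2/PPh3/imidazole gives (10E)-16-iodohexadec-10-ene-1,12-diyne F13. Zinc insertion gives [(6E)-hexadec-6-ene-4,15-diyn-1-yl]zinc iodide F14; alkylzinc iodides are expected to tolerate the acetylenic C–H. Coupling with 18 as in step 12 gives methyl (3S,12E)-3-[(2-methoxypropan-2-yl)peroxy]-6-oxodocos-12-ene-10,21-diynoate F15. The acid/methanol stage then passes through methyl (3S,12E)-3-hydroperoxy-6-oxodocos-12-ene-10,21-diynoate F16 and methyl 2-[(3S)-6-[(6E)-hexadec-6-ene-4,15-diyn-1-yl]-6-hydroxy-1,2-dioxan-3-yl]acetate F17 to the target 24 directly, so the finished peroxide never meets base.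

Further compounds
F1 | step 12 | (2E,12E)-6-oxo-22-(trimethylsilyl)docosa-2,12-diene-10,21-diynal | C[Si](C)(C)C#CCCCCCCC/C=C/C#CCCCC(=O)CC/C=C/C=O
F2 | step 12 | (3S,12E)-3-[(2-methoxypropan-2-yl)peroxy]-6-oxo-22-(trimethylsilyl)docos-12-ene-10,21-diynal | C[Si](C)(C)C#CCCCCCCC/C=C/C#CCCCC(=O)CC[C@@H](CC=O)OOC(C)(C)OC
F3 | step 12 | (3S,12E)-3-[(2-methoxypropan-2-yl)peroxy]-6-oxo-22-(trimethylsilyl)docos-12-ene-10,21-diynoic acid | C[Si](C)(C)C#CCCCCCCC/C=C/C#CCCCC(=O)CC[C@@H](CC(=O)O)OOC(C)(C)OC
F4 | step 9 | pent-4-ynal | C#CCCC=O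
F5 | step 9 | (4R)-oct-1-en-7-yn-4-ol | C#CCC[C@H](CC=C)O
F6 | step 9 | (4R)-oct-1-en-7-yn-4-yl methanesulfonate | C#CCC[C@H](CC=C)OS(C)(=O)=O
F7 | step 9 | (4S)-4-[(2-methoxypropan-2-yl)peroxy]oct-1-en-7-yne | C#CCC[C@@H](CC=C)OOC(C)(C)OC
F8 | step 9 | (3S)-3-[(2-methoxypropan-2-yl)peroxy]hept-6-ynal | C#CCC[C@@H](CC=O)OOC(C)(C)OC
F9 | step 9 | (3S)-3-[(2-methoxypropan-2-yl)peroxy]hept-6-ynoic acid | C#CCC[C@@H](CC(=O)O)OOC(C)(C)OC
F10 | step 9 | methyl (3S)-3-[(2-methoxypropan-2-yl)peroxy]hept-6-ynoate | C#CCC[C@@H](CC(=O)OC)OOC(C)(C)OC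
F11 | step 9 | (4S)-6-methoxy-4-[(2-methoxypropan-2-yl)peroxy]-6-oxohexanoic acid | OC(=O)CC[C@@H](CC(=O)OC)OOC(C)(C)OC
F12 | step 13 | (6E)-hexadec-6-ene-4,15-diyn-1-ol | OCCCC#C/C=C/CCCCCCCC#C
F13 | step 13 | (10E)-16-iodohexadec-10-ene-1,12-diyne | ICCCC#C/C=C/CCCCCCCC#C
F14 | step 13 | [(6E)-hexadec-6-ene-4,15-diyn-1-yl]zinc iodide | I[Zn]CCCC#C/C=C/CCCCCCCC#C
F15 | step 13 | methyl (3S,12E)-3-[(2-methoxypropan-2-yl)peroxy]-6-oxodocos-12-ene-10,21-diynoate | C#CCCCCCCC/C=C/C#CCCCC(=O)CC[C@@H](CC(=O)OC)OOC(C)(C)OC
F16 | step 13 | methyl (3S,12E)-3-hydroperoxy-6-oxodocos-12-ene-10,21-diynoate | C#CCCCCCCC/C=C/C#CCCCC(=O)CC[C@@H](CC(=O)OC)OO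
F17 | step 13 | methyl 2-[(3S)-6-[(6E)-hexadec-6-ene-4,15-diyn-1-yl]-6-hydroxy-1,2-dioxan-3-yl]acetate (C6 epimers) | C#CCCCCCCC/C=C/C#CCCCC1(O)CC[C@@H](CC(=O)OC)OO1
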